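**Retrosynthetic overview** (target numbered as a hexadeca-3,10,14-trien-5-one)
1. Target ⇒ desilylation and enone formation by acyl substitution: an N-methylanilide of the C5 acid plus the (E)-vinyl-lithium from 2-methylbut-3-yn-2-ol.
2. Key bond C6–C7: nickel-hydride radical hydroalkylation of the terminal alkene of the left-hand triene with racemic 2-bromo-N-methyl-N-phenylpropanamide; it joins the halves and sets C6 (R) under ligand control.
3. Left-hand triene ⇒ benzylic bromide + alkenylalane from a homopropargylic silyl ether (C14=C15 E by syn-carboalumination); C12 (R) from a chromium-catalysed asymmetric propargylation of (2E)-3-methylhexa-2,5-dienal, made from pent-1-en-4-yne.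
4. No ring is formed: the benzene ring is bought as o-cresol and functionalised first (Br, OMe, CH2Br, silyl ether).

Assumption: the ligand antipode named in step 11 is taken to give the R configuration at the new centre; if it induces the opposite sense, its mirror-image ligand is used.

**Route**

Step 1
Reactants: 1 o-cresol (2-methylphenol)
Product: 2 4-bromo-2-methylphenol
Conditions: Br2 (1.0 equiv), CH2Cl2, −10 °C
Reagents that add atoms: bromine, BrBr
Why: Electrophilic aromatic bromination in which the OH group directs mainly para at low temperature, the minor 6-bromo isomer being removed by crystallisation.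

Step 2
Reactants: 2 4-bromo-2-methylphenol
Product: 3 4-methoxy-2-methylphenol
Conditions: NaOMe (5 equiv, 25% in MeOH), CuBr (10 mol%), DMF, 110 °C; then 1 M HCl
Reagents that add atoms: sodium methoxide, C[O-].[Na+]
Why: Ullmann-type copper-catalysed methoxylation of the aryl bromide, which tolerates the phenoxide and replaces only bromine.

Step 3
Reactants: 3 4-methoxy-2-methylphenol
Product: 4 2-(hydroxymethyl)-4-methoxy-6-methylphenol
Conditions: 37% aq. HCHO (3 equiv), NaOH (1.1 equiv), H2O, 0 → 23 °C; then AcOH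
Reagents that add atoms: formaldehyde, C=O
Why: Lederer–Manasse hydroxymethylation of the phenoxide, which can only attack the single free ortho position because the para position carries OMe and the other ortho position carries CH3.

Step 4
Reactants: 4 2-(hydroxymethyl)-4-methoxy-6-methylphenol
Product: 5 tert-butyl({2-[(tert-butyldimethylsilyl)oxy]-5-methoxy-3-methylphenyl}methoxy)dimethylsilane
Conditions: TBSCl (2.3 equiv), imidazole (4 equiv), DMF, 23 °C
Reagents that add atoms: tert-butyldimethylsilyl chloride, CC(C)(C)[Si](C)(C)Cl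
Why: Imidazole-promoted silylation of both hydroxyl groups, so the phenol stays masked while the benzylic oxygen is exchanged in the next step.

Step 5
Reactants: 5 tert-butyl({2-[(tert-butyldimethylsilyl)oxy]-5-methoxy-3-methylphenyl}methoxy)dimethylsilane
Product: 6 tert-butyl[2-(bromomethyl)-4-methoxy-6-methylphenoxy]dimethylsilane
Conditions: Ph3PBr2 (1.1 equiv), CH2Cl2, 0 → 23 °C
Reagents that add atoms: triphenylphosphine dibromide, BrP(Br)(c1ccccc1)(c1ccccc1)c1ccccc1
Why: Ph3PBr2 converts the benzylic silyl ether directly into the bromide through an alkoxyphosphonium bromide (Appel-type substitution), while the aryl silyl ether cannot be displaced at an sp2 carbon and stays.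

Step 6
Reactants: 7 pent-1-en-4-yne
Product: 9 (2E)-3-methylhexa-2,5-dien-1-ol, via alkenyldimethylalane 8 (not isolated)
Conditions: AlMe3 (2.0 equiv), Cp2ZrCl2 (0.2 equiv), CH2Cl2, 0 → 23 °C; evaporate; n-BuLi (1.0 equiv), hexane/THF, −30 °C; (CH2O)n (3 equiv), 23 °C; 1 M HCl
Reagents that add atoms: trimethylaluminium, C[Al](C)C; paraformaldehyde (formaldehyde), C=O
Why: Negishi zirconium-catalysed carboalumination adds CH3 and Al syn across the alkyne only (E-alkenylalane), and the derived alanate is hydroxymethylated by formaldehyde with retention of geometry.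

Step 7
Reactants: 9 (2E)-3-methylhexa-2,5-dien-1-ol
Product: 10 (2E)-3-methylhexa-2,5-dienal
Conditions: MnO2 (15 equiv), CH2Cl2, 23 °C; used directly as a solution
Reagents that add atoms: none
Why: MnO2 oxidation is selective for the allylic alcohol and is neutral, so the E geometry and the skipped diene are kept.

Step 8
Reactants: 10 (2E)-3-methylhexa-2,5-dienal; 11 3-bromoprop-1-yne (propargyl bromide)
Product: 12 triethyl{[(4E,6R)-4-methylnona-1,4-dien-8-yn-6-yl]oxy}silane
Conditions: CrCl2 (10 mol%), i-Pr-bis(oxazolinyl)carbazole ligand (12 mol%, enantiomer giving the required 6R configuration of 12), i-Pr2NEt (0.3 equiv), Mn powder (2 equiv), Et3SiCl (1.3 equiv), 11 (1.5 equiv), THF, 23 °C; aq. NaHCO3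
Reagents that add atoms: chlorotriethylsilane, CC[Si](Cl)(CC)CC
Why: Catalytic asymmetric Nozaki–Hiyama propargylation in which divalent chromium (regenerated by Mn) reduces propargyl bromide through a propargyl radical to an allenylchromium species that adds 1,2 to the enal inside the chiral ligand pocket, fixing C6 as R, while Et3SiCl releases the alkoxide as the silyl ether that then serves as protecting group.

Step 9
Reactants: 12 triethyl{[(4E,6R)-4-methylnona-1,4-dien-8-yn-6-yl]oxy}silane; 6 tert-butyl[2-(bromomethyl)-4-methoxy-6-methylphenoxy]dimethylsilane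
Product: 14 tert-butyl{2-[(2E,5R,6E)-3,7-dimethyl-5-(triethylsilyloxy)deca-2,6,9-trien-1-yl]-4-methoxy-6-methylphenoxy}dimethylsilane, via alkenyldimethylalane 13 (not isolated)
Conditions: AlMe3 (2.5 equiv), Cp2ZrCl2 (0.25 equiv), CH2Cl2, 0 → 23 °C; evaporate; 6 (0.9 equiv), Pd(PPh3)4 (5 mol%), THF, 23 °C; aq. potassium sodium tartrate
Reagents that add atoms: trimethylaluminium, C[Al](C)C
Why: Negishi syn-carboalumination of the terminal alkyne (alkenes untouched) followed by palladium-catalysed alkenylalane–benzyl bromide cross-coupling, which transfers the alkenyl group with retention and so gives the E-trisubstituted allyl arene without touching C5.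

Step 10
Reactants: 15 2-bromopropanoyl bromide (racemic); 16 N-methylaniline
Product: 17 rac-2-bromo-N-methyl-N-phenylpropanamide
Conditions: Et3N (1.1 equiv), CH2Cl2, 0 °C
Reagents that add atoms: none
Why: Schotten–Baumann-type N-acylation by the acid bromide at 0 °C, which leaves the secondary bromide in place and gives the racemic electrophile needed for the stereoconvergent coupling.

Step 11
Reactants: 14 tert-butyl{2-[(2E,5R,6E)-3,7-dimethyl-5-(triethylsilyloxy)deca-2,6,9-trien-1-yl]-4-methoxy-6-methylphenoxy}dimethylsilane; 17 rac-2-bromo-N-methyl-N-phenylpropanamide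
Product: 18 (2R,6E,8R,10E)-12-[2-(tert-butyldimethylsilyloxy)-5-methoxy-3-methylphenyl]-N,2,6,10-tetramethyl-N-phenyl-8-(triethylsilyloxy)dodeca-6,10-dienamide
Conditions: NiBr2·glyme (10 mol%), (S,S)-bis(oxazoline) ligand (12 mol%), (EtO)3SiH (2 equiv), K3PO4·H2O (2 equiv), 17 (1.5 equiv), DMA, 23 °C
Reagents that add atoms: none
Why: Nickel-hydride enantioconvergent hydroalkylation (radical C(sp3)–C(sp3) coupling) in which Ni–H adds anti-Markovnikov to the only monosubstituted alkene, halogen-atom abstraction turns both enantiomers of 17 into the same planar α-amido radical, and its capture and reductive elimination at the chiral nickel alkyl set C2 as R under catalyst control, independent of the remote C8 centre.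

Step 12
Reactants: 19 2-methylbut-3-yn-2-ol
Product: 20 (3E)-2-methyl-4-(tributylstannyl)but-3-en-2-ol
Conditions: Bu3SnH (1.1 equiv), PdCl2(PPh3)2 (2 mol%), THF, 0 → 23 °C
Reagents that add atoms: tributyltin hydride, CCCC[SnH](CCCC)CCCC
Why: Palladium-catalysed syn-hydrostannation places tin on the unhindered terminal carbon next to the quaternary carbinol and gives the E-vinylstannane.

Step 13
Reactants: 18 (2R,6E,8R,10E)-12-[2-(tert-butyldimethylsilyloxy)-5-methoxy-3-methylphenyl]-N,2,6,10-tetramethyl-N-phenyl-8-(triethylsilyloxy)dodeca-6,10-dienamide; 20 (3E)-2-methyl-4-(tributylstannyl)but-3-en-2-ol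
Product: 22 (3E,6R,10E,12R,14E)-16-[2-(tert-butyldimethylsilyloxy)-5-methoxy-3-methylphenyl]-2-hydroxy-2,6,10,14-tetramethyl-12-(triethylsilyloxy)hexadeca-3,10,14-trien-5-one, via dilithiated vinyl alkoxide 21 (not isolated)
Conditions: 20 (2.0 equiv), n-BuLi (4.0 equiv), THF, −78 → −40 °C; then 18, −78 °C, 1 h; aq. NH4Cl at −78 °C
Reagents that add atoms: none
Why: Tin–lithium exchange gives the vinyl-lithium with retention of E geometry, and its addition to the N-methylanilide (Weinreb-type acyl substitution through a tetrahedral intermediate that collapses only on quench) gives the enone without over-addition or epimerisation of C6 at −78 °C.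

Step 14
Reactants: 22 (3E,6R,10E,12R,14E)-16-[2-(tert-butyldimethylsilyloxy)-5-methoxy-3-methylphenyl]-2-hydroxy-2,6,10,14-tetramethyl-12-(triethylsilyloxy)hexadeca-3,10,14-trien-5-one
Product: 23 (3E,6R,10E,12R,14E)-2,12-dihydroxy-16-(2-hydroxy-5-methoxy-3-methylphenyl)-2,6,10,14-tetramethylhexadeca-3,10,14-trien-5-one (CNP0214110.1)
Conditions: HF·pyridine, pyridine, THF, 0 → 23 °C
Reagents that add atoms: none
Why: Fluoride-driven cleavage of the aryl and secondary silyl ethers under buffered, mildly acidic conditions leaves the enone, the tertiary allylic alcohol and the C6 centre untouched.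

**Compound list**
1 | o-cresol (2-methylphenol) | Cc1ccccc1O | starting material
2 | 4-bromo-2-methylphenol | Cc1cc(Br)ccc1O | intermediate
3 | 4-methoxy-2-methylphenol | COc1ccc(O)c(C)c1 | intermediate
4 | 2-(hydroxymethyl)-4-methoxy-6-methylphenol | COc1cc(C)c(O)c(CO)c1 | intermediate
5 | tert-butyl({2-[(tert-butyldimethylsilyl)oxy]-5-methoxy-3-methylphenyl}methoxy)dimethylsilane | COc1cc(C)c(O[Si](C)(C)C(C)(C)C)c(CO[Si](C)(C)C(C)(C)C)c1 | intermediate
6 | tert-butyl[2-(bromomethyl)-4-methoxy-6-methylphenoxy]dimethylsilane | COc1cc(C)c(O[Si](C)(C)C(C)(C)C)c(CBr)c1 | intermediate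
7 | pent-1-en-4-yne | C#CCC=C | starting material
8 | dimethyl[(1E)-2-methylpenta-1,4-dien-1-yl]alane | C[Al](C)/C=C(\C)CC=C | intermediate (not isolated)
9 | (2E)-3-methylhexa-2,5-dien-1-ol | OC/C=C(\C)CC=C | intermediate
10 | (2E)-3-methylhexa-2,5-dienal | O=C/C=C(\C)CC=C | intermediate
11 | 3-bromoprop-1-yne (propargyl bromide) | C#CCBr | starting material
12 | triethyl{[(4E,6R)-4-methylnona-1,4-dien-8-yn-6-yl]oxy}silane | C#CC[C@@H](O[Si](CC)(CC)CC)/C=C(\C)CC=C | intermediate
13 | dimethyl{(1E,4R,5E)-2,6-dimethyl-4-[(triethylsilyl)oxy]nona-1,5,8-trien-1-yl}alane | C[Al](C)/C=C(\C)C[C@@H](O[Si](CC)(CC)CC)/C=C(\C)CC=C | intermediate (not isolated)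
14 | tert-butyl{2-[(2E,5R,6E)-3,7-dimethyl-5-(triethylsilyloxy)deca-2,6,9-trien-1-yl]-4-methoxy-6-methylphenoxy}dimethylsilane | COc1cc(C)c(O[Si](C)(C)C(C)(C)C)c(C/C=C(\C)C[C@@H](O[Si](CC)(CC)CC)/C=C(\C)CC=C)c1 | intermediate
15 | 2-bromopropanoyl bromide (racemic) | CC(Br)C(Br)=O | starting material
16 | N-methylaniline | CNc1ccccc1 | starting material
17 | rac-2-bromo-N-methyl-N-phenylpropanamide | CC(Br)C(=O)N(C)c1ccccc1 | intermediate
18 | (2R,6E,8R,10E)-12-[2-(tert-butyldimethylsilyloxy)-5-methoxy-3-methylphenyl]-N,2,6,10-tetramethyl-N-phenyl-8-(triethylsilyloxy)dodeca-6,10-dienamide | COc1cc(C)c(O[Si](C)(C)C(C)(C)C)c(C/C=C(\C)C[C@@H](O[Si](CC)(CC)CC)/C=C(\C)CCC[C@@H](C)C(=O)N(C)c2ccccc2)c1 | intermediate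
19 | 2-methylbut-3-yn-2-ol | C#CC(C)(C)O | starting material
20 | (3E)-2-methyl-4-(tributylstannyl)but-3-en-2-ol | CCCC[Sn](CCCC)(CCCC)/C=C/C(C)(C)O | intermediate
21 | lithium (3E)-4-lithio-2-methylbut-3-en-2-olate | [Li]/C=C/C(C)(C)O[Li] | intermediate (not isolated)
22 | (3E,6R,10E,12R,14E)-16-[2-(tert-butyldimethylsilyloxy)-5-methoxy-3-methylphenyl]-2-hydroxy-2,6,10,14-tetramethyl-12-(triethylsilyloxy)hexadeca-3,10,14-trien-5-one | COc1cc(C)c(O[Si](C)(C)C(C)(C)C)c(C/C=C(\C)C[C@@H](O[Si](CC)(CC)CC)/C=C(\C)CCC[C@@H](C)C(=O)/C=C/C(C)(C)O)c1 | intermediate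
23 | (3E,6R,10E,12R,14E)-2,12-dihydroxy-16-(2-hydroxy-5-methoxy-3-methylphenyl)-2,6,10,14-tetramethylhexadeca-3,10,14-trien-5-one | COc1cc(C)c(O)c(C/C=C(\C)C[C@@H](O)/C=C(\C)CCC[C@@H](C)C(=O)/C=C/C(C)(C)O)c1 | target

**Step count**
Total: 14 steps. Longest linear sequence: 9 steps (1, 2, 3, 4, 5, 9, 11, 13, 14).

**Three steps most likely to fail, with fallbacks**

Step 11 (key radical coupling). The alkene of 14 is part of a skipped diene, so a Markovnikov Ni–H insertion and chain-walking would lead to an allyl-nickel and to coupling at the wrong carbon. The doubly allylic CH2 is also a hydrogen-atom donor towards the α-amido radical. The fallback sets out from 14 and comes back at 18 and replaces the olefin pronucleophile by a preformed alkylzinc. Hydrozirconation of the terminal alkene with Cp2Zr(H)Cl (CH2Cl2, 23 °C) gives chlorobis(cyclopentadienyl){(4E,6R,8E)-10-[2-(tert-butyldimethylsilyloxy)-5-methoxy-3-methylphenyl]-4,8-dimethyl-6-(triethylsilyloxy)deca-4,8-dien-1-yl}zirconium F1. Iodinolysis (I2, 0 °C) gives the primary iodide tert-butyl{2-[(2E,5R,6E)-10-iodo-3,7-dimethyl-5-(triethylsilyloxy)deca-2,6-dien-1-yl]-4-methoxy-6-methylphenoxy}dimethylsilane F2. Zinc insertion (Zn dust, LiCl, THF, 40 °C) gives {(4E,6R,8E)-10-[2-(tert-butyldimethylsilyloxy)-5-methoxy-3-methylphenyl]-4,8-dimethyl-6-(triethylsilyloxy)deca-4,8-dien-1-yl}zinc iodide F3. A nickel-catalysed enantioconvergent Negishi coupling of F3 with racemic 17 (NiCl2·glyme, i-Pr-Pybox, DMI/THF, 0 °C) then gives 18 through the same α-amido radical.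

Step 8 (asymmetric propargylation). The enantioselectivity on a β,β-disubstituted skipped dienal with Et3SiCl as turnover reagent is not assured, and some allenyl carbinol may form. The fallback sets out from 10 and comes back at 12 and uses a closed, boron-based transition state instead of the chromium radical-polar manifold. Allenylboronic acid pinacol ester with the chiral phosphoric acid (R)-TRIP (5 mol%, toluene, 4 Å sieves, 0 °C) gives 4,4,5,5-tetramethyl-2-{[(4E,6R)-4-methylnona-1,4-dien-8-yn-6-yl]oxy}-1,3,2-dioxaborolane F4. Aqueous work-up hydrolyses it to (4E,6R)-4-methylnona-1,4-dien-8-yn-6-ol F5, and Et3SiCl/imidazole (CH2Cl2, 0 °C) gives 12.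

Step 13 (enone from the anilide). The tetrahedral intermediate of an anilide is not chelated, so early collapse and over-addition, or enolisation at C2, are possible. The fallback sets out from 18 and comes back at 22 and goes through the aldehyde oxidation level. Cp2Zr(H)Cl (1.5 equiv, THF, 23 °C) reduces 18 to (2R,6E,8R,10E)-12-[2-(tert-butyldimethylsilyloxy)-5-methoxy-3-methylphenyl]-2,6,10-trimethyl-8-(triethylsilyloxy)dodeca-6,10-dienal F6. Addition of 21 at −78 °C gives (3E,6R,10E,12R,14E)-16-[2-(tert-butyldimethylsilyloxy)-5-methoxy-3-methylphenyl]-2,6,10,14-tetramethyl-12-(triethylsilyloxy)hexadeca-3,10,14-triene-2,5-diol F7 as a mixture of C5 epimers. Dess–Martin periodinane with NaHCO3 (CH2Cl2, 0 °C) oxidises only its secondary allylic alcohol and gives 22.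

**Further compounds**
F1 | step 11 | chlorobis(cyclopentadienyl){(4E,6R,8E)-10-[2-(tert-butyldimethylsilyloxy)-5-methoxy-3-methylphenyl]-4,8-dimethyl-6-(triethylsilyloxy)deca-4,8-dien-1-yl}zirconium | COc1cc(C)c(O[Si](C)(C)C(C)(C)C)c(C/C=C(\C)C[C@@H](O[Si](CC)(CC)CC)/C=C(\C)CCC[Zr](Cl)(C2C=CC=C2)C2C=CC=C2)c1
F2 | step 11 | tert-butyl{2-[(2E,5R,6E)-10-iodo-3,7-dimethyl-5-(triethylsilyloxy)deca-2,6-dien-1-yl]-4-methoxy-6-methylphenoxy}dimethylsilane | COc1cc(C)c(O[Si](C)(C)C(C)(C)C)c(C/C=C(\C)C[C@@H](O[Si](CC)(CC)CC)/C=C(\C)CCCI)c1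
F3 | step 11 | {(4E,6R,8E)-10-[2-(tert-butyldimethylsilyloxy)-5-methoxy-3-methylphenyl]-4,8-dimethyl-6-(triethylsilyloxy)deca-4,8-dien-1-yl}zinc iodide | COc1cc(C)c(O[Si](C)(C)C(C)(C)C)c(C/C=C(\C)C[C@@H](O[Si](CC)(CC)CC)/C=C(\C)CCC[Zn]I)c1
F4 | step 8 | 4,4,5,5-tetramethyl-2-{[(4E,6R)-4-methylnona-1,4-dien-8-yn-6-yl]oxy}-1,3,2-dioxaborolane | C#CC[C@@H](OB1OC(C)(C)C(C)(C)O1)/C=C(\C)CC=C
F5 | step 8 | (4E,6R)-4-methylnona-1,4-dien-8-yn-6-ol | C#CC[C@@H](O)/C=C(\C)CC=C
F6 | step 13 | (2R,6E,8R,10E)-12-[2-(tert-butyldimethylsilyloxy)-5-methoxy-3-methylphenyl]-2,6,10-trimethyl-8-(triethylsilyloxy)dodeca-6,10-dienal | COc1cc(C)c(O[Si](C)(C)C(C)(C)C)c(C/C=C(\C)C[C@@H](O[Si](CC)(CC)CC)/C=C(\C)CCC[C@@H](C)C=O)c1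
F7 | step 13 | (3E,6R,10E,12R,14E)-16-[2-(tert-butyldimethylsilyloxy)-5-methoxy-3-methylphenyl]-2,6,10,14-tetramethyl-12-(triethylsilyloxy)hexadeca-3,10,14-triene-2,5-diol (C5 epimers) | COc1cc(C)c(O[Si](C)(C)C(C)(C)C)c(C/C=C(\C)C[C@@H](O[Si](CC)(CC)CC)/C=C(\C)CCC[C@@H](C)C(O)/C=C/C(C)(C)O)c1
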